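## The problem

Target 20 is a 2-aryl-2,3-dihydrobenzofuran neolignan. With the numbering O1, C2, C3, C3a, C4–C7, C7a, the five-membered ring B (O1, C2, C3, C3a, C7a) is fused to benzo ring A. C2 carries the catechol ring C, C3 a methyl ester, C5 an (E)-acrylate and C7 a free phenol, so ring A is a 1,2,3,5-tetrasubstituted arene with oxygen on two neighbouring carbons (C7a and C7).

The only stereocentres are C2 and C3, both R, which is the 2,3-trans arrangement. C3 is epimerisable next to its ester and trans is the more stable isomer, so C2 can correct C3. Nothing can correct C2, so the absolute configuration has to be introduced deliberately.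

The molecule tolerates little:
- Base at C3–H threatens epimerisation and, worse, E1cB opening of ring B to an achiral cinnamate.
- Acid or base acting on a free para-hydroxybenzyl ether at C2 opens a quinone methide path.
- The catechol is easily oxidised.
- The acrylate forbids hydrogenolysis, and the two methyl esters forbid saponification.

The last steps must therefore be close to neutral, and the phenol protection must leave with fluoride.

The feature that the plan uses is that ring B, taken without ring A, is a trans γ-aryl paraconic ester lactone whose carbonyl carbon is C7a and whose α-carbon is C3a. The enol form of that lactone is an electron-rich two-carbon partner, and the four carbons C4–C7 can come from a 2-pyrone that gives up CO2. In 3,5-dibromo-2-pyrone 12 the two bromines end on C7 and C5, where the target has its phenol and its acrylate.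

## Retrosynthesis

**20 to 19.** The two O–Si bonds of the catechol are cut last. Silyl ethers are the only phenol protection that leaves under buffered fluoride without touching the acrylate, the esters or ring B. Triisopropylsilyl is preferred to tert-butyldimethylsilyl because the aryl ethers must pass through hydroperoxide, an amide base, acetate at 85 °C and perborate. The forward step only has to avoid phenoxide formation.

**19 to 17.** The C7–O bond is traced to a C7–Br bond through boronate 18. Carrying the oxygen through the ring synthesis instead would require a 3-oxygenated pyrone, which is electron-rich and a poor partner for an electron-rich alkene. The forward reaction must borylate a bromide flanked by O1 without disturbing the acrylate.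

**17 to 15 and 16.** The C5–vinyl bond is cut by a Heck disconnection to dibromide 15 and methyl acrylate 16. Putting the acrylate on the pyrone before ring formation would place a second electrophilic alkene beside the ketene acetal; that is kept only as a reserve. The forward step asks for reaction at the C5 bromide in preference to the C7 bromide.

**15 to 10 and 12 (the central cut).** The bonds C3a–C4 and C7a–C7 are cut, removing ring A as the four-carbon unit of pyrone 12 and leaving ring B as silyl ketene acetal 10. The neighbouring cuts inside ring B (O1–C7a, C2–C3, C3–C3a) all leave ring A to be bought or built with four different substituents. This cut makes ring A from a one-step pyrone and sends all the stereochemistry into a monocyclic lactone. The forward reaction needs three things: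
- regiochemistry C3a to pyrone C6 and C7a to pyrone C3, so that the bromines land on C5 and C7;
- loss of CO2 from the bridged adduct 13;
- loss of the exocyclic silanol, not of O1, from diene 14.

**12 to 11.** Both C–Br bonds come from coumalic acid 11, one by bromodecarboxylation and one by ring bromination, in one flask.

**10 to 9 to 8.** The O–Si bond of the ketene acetal is cut back to lactone ester 9, and the ester methyl to paraconic acid 8. The forward enolisation must take the lactone CH2 (C3a) and leave C3–H alone. The pK difference between a lactone and an acyclic ester, and the hindrance at C3, speak for this.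

**8 to 7 to 5 and 2.** Removal of the auxiliary leads to imide lactone 7. Cutting the lactone C–O bond and the C2–C3 bond gives succinyl imide 5 and aldehyde 2, joined in the forward direction by a boron syn aldol reaction through adduct 6. A syn aldol closes directly to the 2,3-trans lactone, so no equilibration is needed, and the (R)-benzyl oxazolidinone 3 gives the (2R,3R) series. Imide 5 comes from 3 and acid chloride 4, and aldehyde 2 from 3,4-dihydroxybenzaldehyde 1.

## Roads not taken

**Alternative 1:** The cut is O1–C7a, with a carbonyl group re-inserted, which leads to the 3-aryl-3,4-dihydroisocoumarin-4-carboxylate A2.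
- Forward step: Ni(cod)2 with 1,2-bis(dicyclohexylphosphino)ethane. Zerovalent nickel would insert into the acyl–oxygen bond of A2, lose CO and form the aryl–oxygen bond to give A1.
- Merits: ring A arrives with the C7 oxygen (benzyl ether) and the C5 carbon (dioxolane) in place. No late C–O bond is formed and no choice between two bromides is needed. The C2–O bond is never broken.
- Weak points:
  - Decarbonylative C–O coupling is established for aryl esters that give diaryl ethers; A2 is an alkyl ester whose acyl–oxygen bond is far less prone to insertion.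
  - The nickel alkoxide formed has a β-hydrogen at C2 and can collapse to a ketone, which destroys the stereocentre.
  - The temperatures such reactions need endanger C3.
  - The ortho benzyloxy group hinders insertion.
  - Three operations follow (acetal cleavage, olefination, debenzylation without hydrogen), the last with a boron trihalide.
- Comparison: alternative 1 is better in the regiochemistry of ring A and in having the C7 oxygen from the start. The chosen plan has to set a site-selective Heck reaction and a borylation–oxidation against that. In return, each elementary event of its key step has a close known counterpart, whereas the nickel step has none for an alkyl lactone.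

**Alternative 2:** The cut is C3–C3a, which moves ring A back to the carbon that becomes the ester carbon and leads to the (2R)-flavanone A4.
- Forward step: PhI(OAc)2 with catalytic H2SO4 in trimethyl orthoformate. The trivalent iodine reagent functionalises the CH2 next to the ketone, ring A migrates from the ketal carbon to that carbon, and the old carbonyl carbon becomes the methyl ester of trans product A3.
- Merits: this ring contraction is known for flavanones and gives the trans ester directly. There is a single bromide and the C7 oxygen is present, so only a Heck reaction and deacetylation follow. In step count after the key step and in precedent on simple substrates it is better than the chosen plan.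
- Weak points:
  - It needs A4 as a single enantiomer of the unnatural 2R series.
  - Flavanones racemise through reversible opening to the hydroxychalcone under acid, and the step uses sulfuric acid.
  - The migrating ring A carries bromine and acetoxy, which lowers its migratory aptitude and gives room to flavone formation or to migration of ring C.
  - The aryl acetates may be methanolysed under the acidic orthoformate conditions.
- Comparison: the chosen plan sets against the shorter sequence an auxiliary-controlled aldol for both stereocentres, in a lactone that has no achiral open form under its own conditions.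

**Alternative 3:** The cut is C2–C3, which leads to aryldiazoacetate A6.
- Forward step: Rh2(S-PTTL)4 or its mirror image. The carbenoid at C3 inserts into a C–H bond of the benzylic O–CH2 group to give the cis ester A7, and DBU in the same flask epimerises C3 to the trans ester A5.
- Merits: this is the best-precedented road to this compound class. It is catalytic in the chiral element and convergent, with one bromide and the C7 oxygen in place. It is clearly shorter than the chosen plan.
- Weak points:
  - The enantioselectivity depends on the substituents near the reacting ether (a bulky silyloxy group ortho to the ether oxygen, a heavily silylated benzyl group) and is not guaranteed at the level of an auxiliary.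
  - Diazo handling and low temperatures are needed.
  - The base epimerisation runs close to the E1cB opening of ring B.
- Comparison: in precedent and step economy alternative 3 is superior. The chosen plan offers a configuration fixed by a stoichiometric auxiliary with separable diastereomers, no diazo compound, and a test of a ring A synthesis that would be new for this class. Its key-step fallback borrows this insertion chemistry.

Key step: step 8

## Route

Step 1
Reactants: 1 3,4-dihydroxybenzaldehyde
Product: 2 3,4-bis(triisopropylsilyloxy)benzaldehyde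
Conditions: TIPSCl, imidazole, DMF, rt
Reagents that add atoms: chlorotriisopropylsilane (TIPSCl), CC(C)[Si](Cl)(C(C)C)C(C)C
Why: Silyl ether formation on both phenols with imidazole as base and catalyst; the triisopropylsilyl aryl ethers should withstand hydroperoxide, amide base, acetate at 85 °C and perborate, and leave with fluoride at the end.

Step 2
Reactants: 3 (4R)-4-benzyl-1,3-oxazolidin-2-one; 4 methyl 4-chloro-4-oxobutanoate
Product: 5 methyl 4-[(4R)-4-benzyl-2-oxo-1,3-oxazolidin-3-yl]-4-oxobutanoate
Conditions: n-BuLi, THF, −78 °C; then 4, −78 to 0 °C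
Reagents that add atoms: none
Why: N-Acylation of the lithiated oxazolidinone by the acid chloride; the methyl ester does not react at this temperature.

Step 3
Reactants: 5 methyl 4-[(4R)-4-benzyl-2-oxo-1,3-oxazolidin-3-yl]-4-oxobutanoate; 2 3,4-bis(triisopropylsilyloxy)benzaldehyde
Product: 7 (4R)-4-benzyl-3-{[(2R,3R)-2-[3,4-bis(triisopropylsilyloxy)phenyl]-5-oxooxolan-3-yl]carbonyl}-1,3-oxazolidin-2-one, via syn-aldol adduct 6 (not isolated)
Conditions: Bu2BOTf, iPr2NEt, CH2Cl2, −78 to 0 °C; 2, −78 °C to rt; then H2O2, pH 7 buffer, MeOH, 0 °C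
Reagents that add atoms: none
Why: Evans syn aldol reaction: Bu2BOTf and iPr2NEt enolise only the imide to the Z boron enolate, which adds to 2 through a chair Zimmerman–Traxler transition state on the face away from the benzyl group, so the (R)-auxiliary sets both centres of 6 as 3R,4R (syn). The aldolate oxygen then closes onto the methyl ester, and a syn aldol necessarily gives the 2,3-trans lactone, here (2R,3R).

Step 4
Reactants: 7 (4R)-4-benzyl-3-{[(2R,3R)-2-[3,4-bis(triisopropylsilyloxy)phenyl]-5-oxooxolan-3-yl]carbonyl}-1,3-oxazolidin-2-one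
Product: 8 (2R,3R)-2-[3,4-bis(triisopropylsilyloxy)phenyl]-5-oxooxolane-3-carboxylic acid
Conditions: LiOH, H2O2, THF/H2O, 0 °C; Na2SO3; then HCl to pH 3
Reagents that add atoms: hydrogen peroxide (as LiOOH), OO
Why: Hydroperoxide cleavage of the N-acyl oxazolidinone: LiOOH attacks the exocyclic imide carbonyl, sulfite reduces the peracid, and any lactone opened in the basic medium should reclose on acidification. Auxiliary 3 is recovered and C2 and C3 are not touched at 0 °C.

Step 5
Reactants: 8 (2R,3R)-2-[3,4-bis(triisopropylsilyloxy)phenyl]-5-oxooxolane-3-carboxylic acid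
Product: 9 methyl (2R,3R)-2-[3,4-bis(triisopropylsilyloxy)phenyl]-5-oxooxolane-3-carboxylate
Conditions: TMSCHN2, MeOH/toluene, 0 °C
Reagents that add atoms: trimethylsilyldiazomethane (TMSCHN2), C[Si](C)(C)C=[N+]=[N-]
Why: Esterification of the acid by the diazoalkane in methanol, a neutral method that touches neither the lactone nor the aryl silyl ethers.

Step 6
Reactants: 9 methyl (2R,3R)-2-[3,4-bis(triisopropylsilyloxy)phenyl]-5-oxooxolane-3-carboxylate
Product: 10 methyl (2R,3R)-5-(tert-butyldimethylsilyloxy)-2-[3,4-bis(triisopropylsilyloxy)phenyl]-2,3-dihydrofuran-3-carboxylate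
Conditions: LiN(SiMe3)2, TBSCl, DMPU, THF, −78 °C
Reagents that add atoms: tert-butyldimethylsilyl chloride (TBSCl), CC(C)(C)[Si](C)(C)Cl
Why: Kinetic enolisation with in situ O-silylation to the silyl ketene acetal: the lactone CH2 is several pK units more acidic and far less hindered than the tertiary C3–H next to the acyclic ester, and the weak amide base with TBSCl present should trap the lactone enolate on oxygen. Compound 10 is freed from salts under pentane and used crude.

Step 7
Reactants: 11 coumalic acid (2-oxo-2H-pyran-5-carboxylic acid)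
Product: 12 3,5-dibromo-2H-pyran-2-one
Conditions: NBS, LiOAc (cat.), MeCN/H2O, rt
Reagents that add atoms: N-bromosuccinimide (NBS), O=C1CCC(=O)N1Br
Why: Acetate-catalysed bromodecarboxylation (Hunsdiecker type) at C5 of the pyrone together with electrophilic bromination at C3, a known one-flask preparation of this pyrone.

Step 8
Reactants: 10 methyl (2R,3R)-5-(tert-butyldimethylsilyloxy)-2-[3,4-bis(triisopropylsilyloxy)phenyl]-2,3-dihydrofuran-3-carboxylate; 12 3,5-dibromo-2H-pyran-2-one
Product: 15 methyl (2R,3R)-5,7-dibromo-2-[3,4-bis(triisopropylsilyloxy)phenyl]-2,3-dihydro-1-benzofuran-3-carboxylate, via bridged lactone cycloadduct 13 (not isolated), via cyclohexadiene silyl ketal 14 (not isolated)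
Conditions: 12 (1.5 equiv), 2,6-di-tert-butyl-4-methylpyridine (0.2 equiv), toluene, rt to 60 °C, then 110 °C
Reagents that add atoms: none
Why: Proposed new method: the closest known reaction type is the inverse-electron-demand Diels–Alder reaction of 3,5-dibromo-2-pyrone and of coumalate esters with acyclic ketene acetals and enol ethers, followed by CO2 extrusion and loss of alcohol to the arene; a lactone-derived cyclic silyl ketene acetal, in which a ring oxygen competes as leaving group, is untested. The nucleophilic carbon C3a of 10 should bond to the electrophilic position 6 of the pyrone and the dioxygenated carbon C7a to the bromine-bearing position 3, a polarity match that places the bromines on C5 and C7; whether concerted or by conjugate addition and ring closure, the result is bridged lactone 13. Ring A closes in this intermolecular [4+2] cycloaddition (C3a–C4 and C7a–C7 formed across the double bond of ring B), and a retro-[4+2] loss of CO2 from 13 on heating gives diene 14, whose C7a is a mixed silyl alkyl ketal. Aromatisation then needs the exocyclic silyloxy group, not O1, to leave: the silanolate is the better nucleofuge (a trialkylsilanol is several pK units more acidic than a secondary alcohol), the cis ring fusion holds it syn to the C3a hydrogen so that it can take the proton within the ion pair, and the hindered pyridine removes the acid that would activate the more basic O1 while being too weak for an anti elimination that would expel O1. No stereocentre made in the step survives (C3a, C7a and both bridgeheads end sp2), so endo/exo and facial selectivity do not matter, and C2 and C3 lie outside the reacting π system and meet no base. The selectivities needed are therefore the regiochemistry of addition, secured by the polarisation of both partners, and the direction of the final elimination, secured by leaving-group ability and geometry. The lower temperature stage lets 10 be consumed before heating, which avoids its thermal O-to-C silyl shift.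

Step 9
Reactants: 15 methyl (2R,3R)-5,7-dibromo-2-[3,4-bis(triisopropylsilyloxy)phenyl]-2,3-dihydro-1-benzofuran-3-carboxylate; 16 methyl acrylate
Product: 17 methyl (2R,3R)-7-bromo-5-[(1E)-3-methoxy-3-oxoprop-1-en-1-yl]-2-[3,4-bis(triisopropylsilyloxy)phenyl]-2,3-dihydro-1-benzofuran-3-carboxylate
Conditions: 16 (1.1 equiv), Pd(OAc)2, P(o-tol)3, Et3N, DMF, 90 °C
Reagents that add atoms: none
Why: Mizoroki–Heck reaction: oxidative addition is expected at the C5 bromide, which has two ortho hydrogens, in preference to the C7 bromide next to O1, and the bulky phosphine with only a slight excess of 16 favours mono-coupling. Syn insertion and syn β-hydride elimination give the E acrylate, and triethylamine is too weak to open ring B.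

Step 10
Reactants: 17 methyl (2R,3R)-7-bromo-5-[(1E)-3-methoxy-3-oxoprop-1-en-1-yl]-2-[3,4-bis(triisopropylsilyloxy)phenyl]-2,3-dihydro-1-benzofuran-3-carboxylate
Product: 19 methyl (2R,3R)-7-hydroxy-5-[(1E)-3-methoxy-3-oxoprop-1-en-1-yl]-2-[3,4-bis(triisopropylsilyloxy)phenyl]-2,3-dihydro-1-benzofuran-3-carboxylate, via aryl pinacol boronate 18 (not isolated)
Conditions: PdCl2(dppf), B2pin2, KOAc, 1,4-dioxane, 85 °C; then NaBO3·4H2O, THF/H2O, rt
Reagents that add atoms: sodium perborate, [Na+].[O-]OB=O (the C7 oxygen); bis(pinacolato)diboron, CC1(C)OB(OC1(C)C)B1OC(C)(C)C(C)(C)O1 (the boryl group of 18)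
Why: Miyaura borylation of the remaining aryl bromide with the weak base KOAc, then oxidation of crude boronate 18 by perborate with aryl migration from boron to oxygen. Neither stage is basic enough to epimerise C3 or to add to the acrylate.

Step 11
Reactants: 19 methyl (2R,3R)-7-hydroxy-5-[(1E)-3-methoxy-3-oxoprop-1-en-1-yl]-2-[3,4-bis(triisopropylsilyloxy)phenyl]-2,3-dihydro-1-benzofuran-3-carboxylate
Product: 20 methyl (2R,3R)-2-(3,4-dihydroxyphenyl)-7-hydroxy-5-[(1E)-3-methoxy-3-oxoprop-1-en-1-yl]-2,3-dihydro-1-benzofuran-3-carboxylate
Conditions: HF·pyridine, pyridine, THF, 0 °C to rt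
Reagents that add atoms: none
Why: Fluoride cleavage of the two aryl silyl ethers under pyridine-buffered, slightly acidic conditions, which should spare both methyl esters, the acrylate and the trans ring B and avoid phenoxide formation and catechol oxidation.

## Compound list

1 | 3,4-dihydroxybenzaldehyde | O=Cc1ccc(O)c(O)c1 | starting material
2 | 3,4-bis(triisopropylsilyloxy)benzaldehyde | O=Cc1ccc(O[Si](C(C)C)(C(C)C)C(C)C)c(O[Si](C(C)C)(C(C)C)C(C)C)c1 | intermediate
3 | (4R)-4-benzyl-1,3-oxazolidin-2-one | O=C1N[C@H](Cc2ccccc2)CO1 | starting material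
4 | methyl 4-chloro-4-oxobutanoate | COC(=O)CCC(Cl)=O | starting material
5 | methyl 4-[(4R)-4-benzyl-2-oxo-1,3-oxazolidin-3-yl]-4-oxobutanoate | COC(=O)CCC(=O)N1[C@H](Cc2ccccc2)COC1=O | intermediate
6 | methyl (3R,4R)-3-{[(4R)-4-benzyl-2-oxo-1,3-oxazolidin-3-yl]carbonyl}-4-hydroxy-4-[3,4-bis(triisopropylsilyloxy)phenyl]butanoate (syn aldol adduct, present as its boron aldolate) | COC(=O)C[C@@H](C(=O)N1[C@H](Cc2ccccc2)COC1=O)[C@@H](O)c1ccc(O[Si](C(C)C)(C(C)C)C(C)C)c(O[Si](C(C)C)(C(C)C)C(C)C)c1 | intermediate (not isolated)
7 | (4R)-4-benzyl-3-{[(2R,3R)-2-[3,4-bis(triisopropylsilyloxy)phenyl]-5-oxooxolan-3-yl]carbonyl}-1,3-oxazolidin-2-one | O=C1C[C@@H](C(=O)N2[C@H](Cc3ccccc3)COC2=O)[C@H](c2ccc(O[Si](C(C)C)(C(C)C)C(C)C)c(O[Si](C(C)C)(C(C)C)C(C)C)c2)O1 | intermediate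
8 | (2R,3R)-2-[3,4-bis(triisopropylsilyloxy)phenyl]-5-oxooxolane-3-carboxylic acid | O=C1C[C@@H](C(=O)O)[C@H](c2ccc(O[Si](C(C)C)(C(C)C)C(C)C)c(O[Si](C(C)C)(C(C)C)C(C)C)c2)O1 | intermediate
9 | methyl (2R,3R)-2-[3,4-bis(triisopropylsilyloxy)phenyl]-5-oxooxolane-3-carboxylate | O=C1C[C@@H](C(=O)OC)[C@H](c2ccc(O[Si](C(C)C)(C(C)C)C(C)C)c(O[Si](C(C)C)(C(C)C)C(C)C)c2)O1 | intermediate
10 | methyl (2R,3R)-5-(tert-butyldimethylsilyloxy)-2-[3,4-bis(triisopropylsilyloxy)phenyl]-2,3-dihydrofuran-3-carboxylate | CC(C)(C)[Si](C)(C)OC1=C[C@@H](C(=O)OC)[C@H](c2ccc(O[Si](C(C)C)(C(C)C)C(C)C)c(O[Si](C(C)C)(C(C)C)C(C)C)c2)O1 | intermediate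
11 | coumalic acid (2-oxo-2H-pyran-5-carboxylic acid) | O=C(O)c1ccc(=O)oc1 | starting material
12 | 3,5-dibromo-2H-pyran-2-one | O=c1occ(Br)cc1Br | intermediate
13 | methyl (2R,3R)-5,7-dibromo-7a-(tert-butyldimethylsilyloxy)-9-oxo-2-[3,4-bis(triisopropylsilyloxy)phenyl]-2,3,3a,4,7,7a-hexahydro-4,7-(epoxymethano)-1-benzofuran-3-carboxylate (bridged lactone, mixture at C3a, C4, C7, C7a) | O=C1OC2C(Br)=CC1(Br)C1(O[Si](C)(C)C(C)(C)C)O[C@@H](c3ccc(O[Si](C(C)C)(C(C)C)C(C)C)c(O[Si](C(C)C)(C(C)C)C(C)C)c3)[C@H](C(=O)OC)C21 | intermediate (not isolated)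
14 | methyl (2R,3R)-5,7-dibromo-7a-(tert-butyldimethylsilyloxy)-2-[3,4-bis(triisopropylsilyloxy)phenyl]-2,3,3a,7a-tetrahydro-1-benzofuran-3-carboxylate (cis-fused diene, mixture at C3a, C7a) | BrC1=CC(Br)=CC2[C@@H](C(=O)OC)[C@H](c3ccc(O[Si](C(C)C)(C(C)C)C(C)C)c(O[Si](C(C)C)(C(C)C)C(C)C)c3)OC12O[Si](C)(C)C(C)(C)C | intermediate (not isolated)
15 | methyl (2R,3R)-5,7-dibromo-2-[3,4-bis(triisopropylsilyloxy)phenyl]-2,3-dihydro-1-benzofuran-3-carboxylate | Brc1cc(Br)c2c(c1)[C@@H](C(=O)OC)[C@H](c1ccc(O[Si](C(C)C)(C(C)C)C(C)C)c(O[Si](C(C)C)(C(C)C)C(C)C)c1)O2 | intermediate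
16 | methyl acrylate | C=CC(=O)OC | starting material
17 | methyl (2R,3R)-7-bromo-5-[(1E)-3-methoxy-3-oxoprop-1-en-1-yl]-2-[3,4-bis(triisopropylsilyloxy)phenyl]-2,3-dihydro-1-benzofuran-3-carboxylate | COC(=O)/C=C/c1cc(Br)c2c(c1)[C@@H](C(=O)OC)[C@H](c1ccc(O[Si](C(C)C)(C(C)C)C(C)C)c(O[Si](C(C)C)(C(C)C)C(C)C)c1)O2 | intermediate
18 | methyl (2R,3R)-5-[(1E)-3-methoxy-3-oxoprop-1-en-1-yl]-7-(4,4,5,5-tetramethyl-1,3,2-dioxaborolan-2-yl)-2-[3,4-bis(triisopropylsilyloxy)phenyl]-2,3-dihydro-1-benzofuran-3-carboxylate | COC(=O)/C=C/c1cc(B3OC(C)(C)C(C)(C)O3)c2c(c1)[C@@H](C(=O)OC)[C@H](c1ccc(O[Si](C(C)C)(C(C)C)C(C)C)c(O[Si](C(C)C)(C(C)C)C(C)C)c1)O2 | intermediate (not isolated)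
19 | methyl (2R,3R)-7-hydroxy-5-[(1E)-3-methoxy-3-oxoprop-1-en-1-yl]-2-[3,4-bis(triisopropylsilyloxy)phenyl]-2,3-dihydro-1-benzofuran-3-carboxylate | COC(=O)/C=C/c1cc(O)c2c(c1)[C@@H](C(=O)OC)[C@H](c1ccc(O[Si](C(C)C)(C(C)C)C(C)C)c(O[Si](C(C)C)(C(C)C)C(C)C)c1)O2 | intermediate
20 | methyl (2R,3R)-2-(3,4-dihydroxyphenyl)-7-hydroxy-5-[(1E)-3-methoxy-3-oxoprop-1-en-1-yl]-2,3-dihydro-1-benzofuran-3-carboxylate | COC(=O)/C=C/c1cc(O)c2c(c1)[C@@H](C(=O)OC)[C@H](c1ccc(O)c(O)c1)O2 | target

## Step count and least certain steps

Total: 11 steps. Longest linear sequence: 9 steps (1 or 2, then 3, 4, 5, 6, 8, 9, 10, 11). Step 7 is a one-step side branch.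

**Step 8 (key step, proposed new method).**
- Most likely failure: aromatisation by the wrong heterolysis at C7a, that is loss of the ring oxygen O1 with opening of ring B, if traces of acid activate O1 or a base induces anti elimination. A second failure is conjugate addition at pyrone C6 followed by silyl transfer without ring closure. A third is return of the ketene acetal to lactone 9 by adventitious protonation.
- Fallback (known chemistry, intramolecular C–H insertion of a rhodium carbenoid): it sets out from aldehyde 2 and comes back at 15. Aldehyde 2 is reduced (NaBH4, MeOH) to [3,4-bis(triisopropylsilyloxy)phenyl]methanol F1. Methyl 2-(3,5-dibromo-2-hydroxyphenyl)acetate F2, prepared by dibromination (Br2, AcOH) of its commercial parent ester, is joined to F1 by a Mitsunobu reaction (PPh3, DIAD, THF) to give the benzyl ether methyl 2-[3,5-dibromo-2-({3,4-bis(triisopropylsilyloxy)phenyl}methoxy)phenyl]acetate F3. Regitz diazo transfer (p-ABSA, DBU, MeCN) gives the aryldiazoacetate F4. Rh2(S-PTTL)4 (dirhodium tetrakis[N-phthaloyl-(S)-tert-leucinate]), or its mirror-image complex if that is the one that delivers 2R, in toluene at low temperature should insert the carbenoid into the benzylic O–CH2 bond to give the cis ester methyl (2R,3S)-5,7-dibromo-2-[3,4-bis(triisopropylsilyloxy)phenyl]-2,3-dihydro-1-benzofuran-3-carboxylate F5. DBU then epimerises C3 to the trans ester 15.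

**Step 6.**
- Most likely failure: competing deprotonation at C3–H, which leads to E1cB opening of the lactone to an alkylidene succinate or to epimerisation; C-silylation is a lesser risk.
- Fallback (removes the acidic ester before enolisation): it sets out from acid 8 and comes back at 15. Acid 8 with two equivalents of LiN(SiMe3)2 forms the carboxylate–lactone enolate dianion, the kind of dianion known from α-alkylation of paraconic acids. TBSCl should give the bis-silyl compound tert-butyldimethylsilyl (2R,3R)-5-(tert-butyldimethylsilyloxy)-2-[3,4-bis(triisopropylsilyloxy)phenyl]-2,3-dihydrofuran-3-carboxylate F6. F6 is taken through the conditions of step 8 with 12 to the silyl ester tert-butyldimethylsilyl (2R,3R)-5,7-dibromo-2-[3,4-bis(triisopropylsilyloxy)phenyl]-2,3-dihydro-1-benzofuran-3-carboxylate F7. Aqueous work-up hydrolyses F7 to (2R,3R)-5,7-dibromo-2-[3,4-bis(triisopropylsilyloxy)phenyl]-2,3-dihydro-1-benzofuran-3-carboxylic acid F8, and TMSCHN2 in methanol gives 15.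

**Step 9.**
- Most likely failure: poor site selectivity in the oxidative addition, giving coupling at C7 or at both bromides; the preference for C5 rests on sterics alone.
- Fallback (puts the acrylate on the pyrone before ring A is made): it sets out from pyrone 12 and comes back at 17. Stille coupling of 12 with methyl (E)-3-(tributylstannyl)acrylate under the copper iodide (CuI)-promoted conditions in DMF with Pd(PPh3)4, which direct this pyrone to react at C5, should give methyl (2E)-3-(5-bromo-6-oxo-6H-pyran-3-yl)prop-2-enoate F9. F9 and ketene acetal 10 under the conditions of step 8 would then give 17 directly.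

**Step 10.**
- Most likely failure: hydrodebromination in place of borylation at the hindered C7 position, or partial loss of aryl silyl ethers and attack on the acrylate during the oxidation.
- Fallback (oxygen first, Heck second): it sets out from dibromide 15 and comes back at 19. Bromine–magnesium exchange with i-PrMgCl·LiCl at low temperature, directed to the bromide ortho to O1, trapping with B(OMe)3 and oxidation with H2O2 in the same flask should give methyl (2R,3R)-5-bromo-7-hydroxy-2-[3,4-bis(triisopropylsilyloxy)phenyl]-2,3-dihydro-1-benzofuran-3-carboxylate F10. The Heck reaction of step 9 on its single bromide with 16 then gives 19. The acidity of C3–H toward the aryl Grignard is the point to watch on this path.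

## Further compounds

F1 | step 8 | [3,4-bis(triisopropylsilyloxy)phenyl]methanol | OCc1ccc(O[Si](C(C)C)(C(C)C)C(C)C)c(O[Si](C(C)C)(C(C)C)C(C)C)c1
F2 | step 8 | methyl 2-(3,5-dibromo-2-hydroxyphenyl)acetate | COC(=O)Cc1cc(Br)cc(Br)c1O
F3 | step 8 | methyl 2-[3,5-dibromo-2-({3,4-bis(triisopropylsilyloxy)phenyl}methoxy)phenyl]acetate | COC(=O)Cc1cc(Br)cc(Br)c1OCc1ccc(O[Si](C(C)C)(C(C)C)C(C)C)c(O[Si](C(C)C)(C(C)C)C(C)C)c1
F4 | step 8 | methyl 2-diazo-2-[3,5-dibromo-2-({3,4-bis(triisopropylsilyloxy)phenyl}methoxy)phenyl]acetate | COC(=O)C(=[N+]=[N-])c1cc(Br)cc(Br)c1OCc1ccc(O[Si](C(C)C)(C(C)C)C(C)C)c(O[Si](C(C)C)(C(C)C)C(C)C)c1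
F5 | step 8 | methyl (2R,3S)-5,7-dibromo-2-[3,4-bis(triisopropylsilyloxy)phenyl]-2,3-dihydro-1-benzofuran-3-carboxylate | Brc1cc(Br)c2c(c1)[C@H](C(=O)OC)[C@H](c1ccc(O[Si](C(C)C)(C(C)C)C(C)C)c(O[Si](C(C)C)(C(C)C)C(C)C)c1)O2
F6 | step 6 | tert-butyldimethylsilyl (2R,3R)-5-(tert-butyldimethylsilyloxy)-2-[3,4-bis(triisopropylsilyloxy)phenyl]-2,3-dihydrofuran-3-carboxylate | CC(C)(C)[Si](C)(C)OC1=C[C@@H](C(=O)O[Si](C)(C)C(C)(C)C)[C@H](c2ccc(O[Si](C(C)C)(C(C)C)C(C)C)c(O[Si](C(C)C)(C(C)C)C(C)C)c2)O1
F7 | step 6 | tert-butyldimethylsilyl (2R,3R)-5,7-dibromo-2-[3,4-bis(triisopropylsilyloxy)phenyl]-2,3-dihydro-1-benzofuran-3-carboxylate | Brc1cc(Br)c2c(c1)[C@@H](C(=O)O[Si](C)(C)C(C)(C)C)[C@H](c1ccc(O[Si](C(C)C)(C(C)C)C(C)C)c(O[Si](C(C)C)(C(C)C)C(C)C)c1)O2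
F8 | step 6 | (2R,3R)-5,7-dibromo-2-[3,4-bis(triisopropylsilyloxy)phenyl]-2,3-dihydro-1-benzofuran-3-carboxylic acid | Brc1cc(Br)c2c(c1)[C@@H](C(=O)O)[C@H](c1ccc(O[Si](C(C)C)(C(C)C)C(C)C)c(O[Si](C(C)C)(C(C)C)C(C)C)c1)O2
F9 | step 9 | methyl (2E)-3-(5-bromo-6-oxo-6H-pyran-3-yl)prop-2-enoate | COC(=O)/C=C/c1cc(Br)c(=O)oc1
F10 | step 10 | methyl (2R,3R)-5-bromo-7-hydroxy-2-[3,4-bis(triisopropylsilyloxy)phenyl]-2,3-dihydro-1-benzofuran-3-carboxylate | Brc1cc(O)c2c(c1)[C@@H](C(=O)OC)[C@H](c1ccc(O[Si](C(C)C)(C(C)C)C(C)C)c(O[Si](C(C)C)(C(C)C)C(C)C)c1)O2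
A1 | alternative 1 | methyl (2R,3R)-7-(benzyloxy)-2-[3,4-bis(benzyloxy)phenyl]-5-(1,3-dioxolan-2-yl)-2,3-dihydro-1-benzofuran-3-carboxylate | C1(OCCO1)c1cc(OCc3ccccc3)c2c(c1)[C@@H](C(=O)OC)[C@H](c1ccc(OCc3ccccc3)c(OCc3ccccc3)c1)O2
A2 | alternative 1 | methyl (3R,4R)-8-(benzyloxy)-3-[3,4-bis(benzyloxy)phenyl]-6-(1,3-dioxolan-2-yl)-1-oxo-3,4-dihydro-1H-2-benzopyran-4-carboxylate | O=C1O[C@@H](c3ccc(OCc4ccccc4)c(OCc4ccccc4)c3)[C@H](C(=O)OC)c2cc(C3OCCO3)cc(OCc3ccccc3)c12
A3 | alternative 2 | methyl (2R,3R)-7-acetoxy-5-bromo-2-(3,4-diacetoxyphenyl)-2,3-dihydro-1-benzofuran-3-carboxylate | Brc1cc(OC(C)=O)c2c(c1)[C@@H](C(=O)OC)[C@H](c1ccc(OC(C)=O)c(OC(C)=O)c1)O2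
A4 | alternative 2 | (2R)-8-acetoxy-6-bromo-2-(3,4-diacetoxyphenyl)-2,3-dihydro-4H-chromen-4-one | O=C1C[C@H](c2ccc(OC(C)=O)c(OC(C)=O)c2)Oc2c(OC(C)=O)cc(Br)cc12
A5 | alternative 3 | methyl (2R,3R)-5-bromo-7-(tert-butyldimethylsilyloxy)-2-[3,4-bis(tert-butyldimethylsilyloxy)phenyl]-2,3-dihydro-1-benzofuran-3-carboxylate | Brc1cc(O[Si](C)(C)C(C)(C)C)c2c(c1)[C@@H](C(=O)OC)[C@H](c1ccc(O[Si](C)(C)C(C)(C)C)c(O[Si](C)(C)C(C)(C)C)c1)O2
A6 | alternative 3 | methyl 2-[5-bromo-3-(tert-butyldimethylsilyloxy)-2-({3,4-bis(tert-butyldimethylsilyloxy)phenyl}methoxy)phenyl]-2-diazoacetate | COC(=O)C(=[N+]=[N-])c1cc(Br)cc(O[Si](C)(C)C(C)(C)C)c1OCc1ccc(O[Si](C)(C)C(C)(C)C)c(O[Si](C)(C)C(C)(C)C)c1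
A7 | alternative 3 | methyl (2R,3S)-5-bromo-7-(tert-butyldimethylsilyloxy)-2-[3,4-bis(tert-butyldimethylsilyloxy)phenyl]-2,3-dihydro-1-benzofuran-3-carboxylate | Brc1cc(O[Si](C)(C)C(C)(C)C)c2c(c1)[C@H](C(=O)OC)[C@H](c1ccc(O[Si](C)(C)C(C)(C)C)c(O[Si](C)(C)C(C)(C)C)c1)O2
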